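**Target:** (2S)-5,7-dihydroxy-2-(4-methoxyphenyl)-8-(3-methylbut-2-en-1-yl)chroman-4-one, i.e. (2S)-4'-O-methyl-8-prenylnaringenin, C21H22O5. The single stereocentre C2 is S.

**Assumption:** (2S)-isosakuranetin (4'-O-methylnaringenin, CAS 480-43-3) is bought as the natural S enantiomer and its ee is confirmed by chiral HPLC before use.

## Retrosynthetic overview

1. Target ⇒ its 7-O-acetate (near-neutral deacetylation as the last step).
2. C8–prenyl bond ⇒ 5-O-prenyl ether by an Eu(III)-catalysed Claisen–Cope relay (O5 → C6 → C8), which fixes the 8-regiochemistry.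
3. 5-O-prenyl ether ⇒ Mitsunobu coupling of the chelated 5-OH with prenol (base-free, so the flavanone is not opened).
4. 7-O-acetate ⇒ (2S)-isosakuranetin by selective acetylation of the non-chelated 7-OH.
5. Rings: none are formed. The chromanone (A/C) and anisyl (B) rings and the C2 stereocentre come intact from the chiral-pool flavanone; only the C8–C bond is made.

## Route

**Step 1**
Reactants: 1, (2S)-isosakuranetin [(2S)-5,7-dihydroxy-2-(4-methoxyphenyl)chroman-4-one]; 2, acetic anhydride
Product: 3, (2S)-7-acetoxy-5-hydroxy-2-(4-methoxyphenyl)chroman-4-one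
Conditions: Ac2O (1.1 equiv), pyridine, CH2Cl2, 0 °C → rt
Reagents that add atoms: acetic anhydride, CC(=O)OC(C)=O
Why: Chemoselective O-acylation: the 7-OH is free and the more acidic phenol, while the 5-OH is locked in a hydrogen bond to C4=O and stays unreacted with one equivalent; C2 is untouched.

**Step 2**
Reactants: 3, (2S)-7-acetoxy-5-hydroxy-2-(4-methoxyphenyl)chroman-4-one; 4, 3-methylbut-2-en-1-ol (prenol)
Product: 5, (2S)-7-acetoxy-2-(4-methoxyphenyl)-5-[(3-methylbut-2-en-1-yl)oxy]chroman-4-one
Conditions: prenol (1.5 equiv), PPh3, DIAD, THF, 0 °C → rt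
Reagents that add atoms: 3-methylbut-2-en-1-ol, CC(C)=CCO
Why: Mitsunobu etherification gives SN2 O-alkylation at the primary allylic carbon under neutral conditions, so the aryl acetate survives and no base-induced retro-oxa-Michael opening (racemisation via the chalcone) can occur.

**Step 3**
Reactants: 5, (2S)-7-acetoxy-2-(4-methoxyphenyl)-5-[(3-methylbut-2-en-1-yl)oxy]chroman-4-one
Product: 6, (2S)-7-acetoxy-5-hydroxy-2-(4-methoxyphenyl)-8-(3-methylbut-2-en-1-yl)chroman-4-one
Conditions: Eu(fod)3 (10 mol %), CHCl3, 60 °C (sealed tube); chromatography to remove the 6-(1,1-dimethylallyl) isomer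
Reagents that add atoms: none
Why: Tandem aromatic Claisen–Cope (para-Claisen) rearrangement: Eu(III) chelated by C4=O and O5 accelerates the [3,3] shift to C6, and the resulting 6-(1,1-dimethylallyl) dienone undergoes a Cope [3,3] shift to C8 and then re-aromatises. The two allyl inversions deliver a normal prenyl group at C8 and regenerate the 5-OH; C2 is remote and keeps its S configuration.

**Step 4**
Reactants: 6, (2S)-7-acetoxy-5-hydroxy-2-(4-methoxyphenyl)-8-(3-methylbut-2-en-1-yl)chroman-4-one
Product: 7, (2S)-5,7-dihydroxy-2-(4-methoxyphenyl)-8-(3-methylbut-2-en-1-yl)chroman-4-one (target)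
Conditions: NH4OAc (10 equiv), MeOH–H2O (4:1), rt
Reagents that add atoms: none
Why: Near-neutral solvolysis of the phenolic acetate avoids strong base (chalcone opening and racemisation at C2) and strong acid (cyclisation of the prenyl group onto the 7-OH to a chroman). The final ee is confirmed by chiral HPLC.

## Compound list

1 | (2S)-isosakuranetin; (2S)-5,7-dihydroxy-2-(4-methoxyphenyl)chroman-4-one | COc1ccc([C@@H]2CC(=O)c3c(O)cc(O)cc3O2)cc1 | starting material
2 | acetic anhydride | CC(=O)OC(C)=O | starting material
3 | (2S)-7-acetoxy-5-hydroxy-2-(4-methoxyphenyl)chroman-4-one | COc1ccc([C@@H]2CC(=O)c3c(O)cc(OC(C)=O)cc3O2)cc1 | intermediate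
4 | 3-methylbut-2-en-1-ol (prenol) | CC(C)=CCO | starting material
5 | (2S)-7-acetoxy-2-(4-methoxyphenyl)-5-[(3-methylbut-2-en-1-yl)oxy]chroman-4-one | COc1ccc([C@@H]2CC(=O)c3c(OCC=C(C)C)cc(OC(C)=O)cc3O2)cc1 | intermediate
6 | (2S)-7-acetoxy-5-hydroxy-2-(4-methoxyphenyl)-8-(3-methylbut-2-en-1-yl)chroman-4-one | COc1ccc([C@@H]2CC(=O)c3c(O)cc(OC(C)=O)c(CC=C(C)C)c3O2)cc1 | intermediate
7 | (2S)-5,7-dihydroxy-2-(4-methoxyphenyl)-8-(3-methylbut-2-en-1-yl)chroman-4-one | COc1ccc([C@@H]2CC(=O)c3c(O)cc(O)c(CC=C(C)C)c3O2)cc1 | target

## Summary

Total step count: 4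
Longest linear sequence: 4 (fully linear from 1)

Three steps most likely to fail, each with a fallback that changes the approach:

1. **Step 3 (Claisen–Cope).** The Cope relay may stall, giving the 6-(1,1-dimethylallyl) or 6-prenyl isomers instead of the 8-prenyl product. Fallback: make the C8–C bond by cross-coupling in the achiral chromone series and set C2 afterwards. That is, 5,7-bis(MOM-oxy)chromone → C8 iodination (NIS) → Pd-catalysed prenylation (prenyl-Bpin or prenyl-SnBu3) → Rh(I)/chiral bisphosphine asymmetric 1,4-addition of 4-methoxyphenylboronic acid (ligand enantiomer chosen for 2S) → MOM removal.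

2. **Step 2 (Mitsunobu on the chelated, hindered 5-OH).** The reaction may be sluggish or give SN2' or C-alkylation products. Fallback: give up stereoretention at this stage. Alkylate a 7-O-MOM analogue with prenyl bromide/K2CO3 (accepting racemisation through the chalcone), carry the racemate through rearrangement and deprotection, and resolve the final flavanone by preparative chiral HPLC.

3. **Step 4 (deacetylation, and overall ee).** Partial racemisation via retro-oxa-Michael opening, or chroman formation, could occur during unmasking. Fallback: change the protecting-group strategy from step 1, using a 7-O-TIPS ether (TIPSCl, imidazole) carried through steps 2–3 and removed with HF·pyridine in THF at 0 °C. If the purchased 1 is itself of low ee, prepare (S)-1 by catalytic asymmetric 1,4-addition of 4-methoxyphenylboronic acid to a 5,7-diprotected chromone instead of relying on the chiral pool.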